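(The constants were set for the occasion; the run is a simulation.)

The fresh carrier does two things in this flask: it turns starting material into product, and it dies to spent catalyst.

    spent carrier + salt in the second phase ⇌ fresh carrier + spent salt in the second phase (K1 = 0.989, k1 = 67.7 /M/s)
    fresh carrier → spent catalyst (k2 = 0.0488 /s)
    starting material + fresh carrier → product + spent carrier (k3 = 55.4 /M/s)

- red: starting material 0.010 M; salt in the second phase 0.0180 M; spent carrier 0.51 mM; time 1.5 min; volume of the second phase over the first 2.0
- grey: starting material 0.010 M; salt in the second phase 0.0180 M; spent carrier 0.77 mM; time 1.5 min; volume of the second phase over the first 2.0

- in the second phase: salt in the second phase, spent salt in the second phase; everything else is in the first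
- charges count per volume of the first phase; a concentration in a rate is the amount of a species over the volume of its own phase; every rate counts per litre of the first phase
- run time (red): 1.5 min

1. which of these there is most of at the end, counted by the starting material in it, red (starting material / product)
2. which of these there is most of at the end, counted by the starting material in it, grey (starting material / product)
3. how much there is at the end of the one of these that leads, in percent of the starting material charged: red
4. how much there is at the end of the one of these that leads, in percent of the starting material charged: grey

Both of those rates carry [fresh carrier], so it cancels in their ratio. We therefore go to logarithms. The ln of charged over remaining [starting material] equals [spent catalyst] times the reach, which is the constant of conversion over the constant of death: 55.4 /M/s over 0.0488 /s, or 1.14 /mM.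

Now the settings, by hand. The charge of spent carrier enters the exponent directly, so we expect it to matter most. Salt comes next. In its own phase it stands at 9.00 mM, which gives a pseudo-first-order rate of making fresh carrier of 0.609 /s. Conversion uses fresh carrier at 0.554 /s and death at 0.0488 /s. Holding these starting rates, the fresh share is 0.503, about half. More salt raises that share and speeds the death, and the exponent grows with the spent part of the charge. Starting material acts on the same share.

Time comes last. The catalyst's half-life is then 0.471 min, shorter than the run, so we reckon 89.0% of the charge dead by 1.5 min. The exponent is 0.515 for red, which leaves 59.8% of the starting material. For grey it is 0.778, which gives 54.1% product. Against the crossing at 0.693, red falls short and grey passes.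

The forecast says starting material at 60% for red and product at 53% for grey, on the ground that “the final conversion depends mainly on the carrier charge”. Its grey figure stands slightly below ours.

The flask gives starting material at 60.1% for red and product at 53.3% for grey. Red's settings rank spent carrier (8.3 points), then time (2.7 points), then salt in the second phase (1.8 points), then starting material (1.6 points). With red's 87.8% of its catalyst spent, the reach leaves 60.1%, and the flask holds 60.1%. A neighbouring flask is red with 8.7 × 10⁻⁴ M of spent carrier. Our unchanged 89.0% gives it an exponent of 0.879, which leaves 41.5%. In that flask 86.7% of the catalyst is spent, product leads, and the starting material left is 42.5%.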